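(The readings were generated by integration for substances that don't exist.)

3 questions stand over the west run, and behind them lies a decision: to leave its charge as set, or to change it first.

| setting | north-east | north-west | south-west | south | west |
|---|---|---|---|---|---|
| Z | 0.400 M | 0.240 M | 0.600 M | 0.400 M | 0.800 M |
| Q | 0.440 M | 0.280 M | 0.440 M | 0.220 M | 0.150 M |
| time |  |  |  |  | 85 min |

| run | time / min | [G] / M |
|---|---|---|
| north-east run | 3.4 | 0.0374 |
| north-east run | 6.5 | 0.0622 |
| north-east run | 12 | 0.0934 |
| north-east run | 23 | 0.1306 |
| north-east run | 45 | 0.1590 |
| north-east run | 85 | 0.1777 |
| north-west run | 3.4 | 0.0104 |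
| north-west run | 6.5 | 0.0211 |
| north-west run | 12 | 0.0350 |
| north-west run | 23 | 0.0494 |
| north-west run | 45 | 0.0630 |
| north-west run | 85 | 0.0736 |
| south-west run | 3.4 | 0.0444 |
| south-west run | 6.5 | 0.0773 |
| south-west run | 12 | 0.1117 |
| south-west run | 23 | 0.1514 |
| south-west run | 45 | 0.1858 |
| south-west run | 85 | 0.2014 |
| south run | 3.4 | 0.0114 |
| south run | 6.5 | 0.0169 |
| south run | 12 | 0.0287 |
| south run | 23 | 0.0428 |
| south run | 45 | 0.0526 |
| south run | 85 | 0.0628 |

(standard deviation of a reading: 0.001 M)

* the power of [Q] that the first rate follows, about the charge of the north-east run; measure it at two percent of Z made into G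
* the power of [Z] that the first rate follows, about the charge of the north-east run; measure it at two percent of Z made into G (one fixed amount of G, the same in the runs compared)
* G in the west run at 85 min, as a share of the Z charged

- Overall: Z + Q -> G.
- Constant volume, constant temperature.
- A reading of a species includes what of it is bound.
- "The second partner" is Q.
- An order is taken over about fifteen percent of the charge, up and down.

The decision hangs on how the early rate depends on each partner. At 6.5 min the north-east run has made 3.68 times the G of the south run, which holds half its Q, so the order in Q reads 1.88. The south-west run against the north-east run reads 0.536 for Z. Taking these as 2 and 0.5, the rate per Q goes as cQ·√cZ, a group by which flasks can be compared.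

By the overall equation Q is the limiting reagent in the west run, so its yield is best counted per Q. Kept from the south run is 0.285, the turnover count: G made by 85 min per Q charged. The count is 0.404 in the north-east run and 0.458 in the south-west run, where the group is larger. The west group is 0.964 of the south group. The north-west run has a similar group but a count of 0.263, and it turned 30.7% of its Z against 15.7% in the south run. The west run, with Z in large excess, therefore stands nearer the south run. The south count of 0.285, carried over to the Q and Z of the west charge, gives 5.35% of the Z charged as the reckoning here. The charge stays as set: with twice the Z of the south run and less Q, it changes both partners while the group stays at 0.964 of the south value.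

The forecast, which held that “All runs stall far short of reagent exhaustion”, gave 1.8 for Q, 0.5 for Z and 6%, a share above the reckoning here.

The west run gives 5.39%. About the charge of the north-east run, the order in Q is 2.1, above the forecast, and the order in Z is 0.56. The turnover count of the west run is 0.287, against 0.285 from the south run.

    Z + 2 Q → G + Q (1.134 M⁻² min⁻¹)
    Q → Qe (0.01476 min⁻¹)
    2 Z ⇌ Z2, settled at all times (49.60 M⁻¹)

With the association of 2 Z to Z2 taken away, the order in Z about the north-east charge is 1.0 instead of 0.56. With the same association taken away, the west run reaches 13.6% of its Z instead of 5.39%, a turnover count of 0.727.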